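## Analysis of the target

Numbering used throughout: chromene O1, C2, C3, C4, C4a, C5–C8, C8a; side chain C1'–C4'; ring A is the 2,4-dihydroxyphenyl ring, ring B the benzene ring of the chromene, ring C the pyran ring.

The target 22 is a dihydrochalcone. A 2,2-disubstituted 2H-chromene carries a free phenol at C8 and, at C5, a CH2CH2C(=O) bridge to ring A. The only stereocentre is C2, a fully substituted carbon of R configuration bonded to O1, the sp2 carbon C3, a methyl group and C1' of an (E)-4-hydroxy-4-methylpent-2-enyl chain. No second stereocentre can relay to it, so a catalyst or reagent must set it, and the C2'=C3' alkene must be E. The sensitive groups are the tertiary allylic alcohol (ionises with acid), the three phenols (the C8 phenol is an oxidisable catechol monoether) and the aryl ketone (does not survive organometallic reagents). The 2H-chromene is sensitive to acid, and light or strong heating can open it by a retro-oxa-6π process, which would erase C2. The synthesis is hard because methyl and CH2R at C2 differ little, ring B is 1,2,3,4-tetrasubstituted, and the C3=C4 alkene should be present without a late dehydrogenation. The strategy rests on one feature: both carbon substituents at C2 other than methyl, C3 (with C4) and C1' (with C2'), can be traced back to ethynyl groups. The aryl ether of a diethynyl methyl carbinol is achiral with C2 prochiral. Because C8 is oxygenated, the only aryl C–H ortho to O1 is the future C4a. Hydroarylation of one alkyne therefore closes ring C, creates C3=C4 and makes C2 stereogenic in one operation, and the untouched alkyne remains as the latent C1'–C2' unit.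

## Retrosynthetic reasoning

**22 to 21 (O–Si bonds).** All three phenols are masked as triisopropylsilyl ethers, so one buffered fluoride treatment ends the route. The tertiary alcohol needs no protection. This keeps acid away from the allylic alcohol and the chromene.

**21 to 17 and 20 (C5–CH2 bond of the bridge).** This cut separates the achiral ring A ketone unit from the chromene. The ketone cannot be present during the Grignard and borane steps, so it is introduced late. Cyclopropanol 20 acts as a homoenolate (β-acyl carbanion) equivalent towards the aryl bromide under palladium catalysis. The bromine is carried at C5 from the first aromatic building block. Cutting the acyl–ring A bond (Friedel–Crafts or Fries chemistry) would need Lewis acid on the chromene. Cutting the CH2–CH2 bond (aldol to a chalcone) would need a later conjugate reduction beside two other alkenes.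

**17 to 15 to 14 (two C4'–CH3 bonds, then C2'=C3').** The tertiary alcohol comes from an enoate and a methyl organomagnesium reagent. The E alkene comes from a stabilised phosphorus ylide and aldehyde 14, in which C1' is already a CH2 group.

**14 to 12 (change of oxidation level).** An aldehyde at C2' is the anti-Markovnikov hydration product of a terminal alkyne. An ethynyl group at C2 is therefore the most direct precursor of C1'–C2', reached in one step by hydroboration and oxidation.

**12 to 11 (C4–C4a bond, key disconnection).** Cutting the aryl–vinyl bond of ring C leads back to the achiral diethynyl carbinol aryl ether 11. The forward reaction must add the C4a–H bond across one of two enantiotopic alkynes, in the 6-endo sense, with a chiral cationic gold complex choosing the alkyne. Nothing else in the molecule needs adjusting afterwards: the alkene is in place and the second alkyne is the side-chain handle.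

**11 to 10 to 8 to 7 and 6 (C8 O–Si bond, C8 oxygen from a formyl group, O1–C2 bond).** The tertiary propargylic ether bond is made by copper-catalysed substitution of carbonate 6 with a phenol. A monosilylated catechol was avoided as the phenol partner, because such phenoxides pass silicon between the two oxygens under base and the regiochemistry would be lost. In salicylaldehyde 7 the hydroxyl is meta to bromine and becomes O1. The formyl carbon is para to bromine and is exchanged for the C8 oxygen by a Baeyer–Villiger oxidation after the ether is in place. The regiochemistry is thus fixed by the starting material. Silylation comes last, so no phenoxide ever sits next to a silyl ether.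

**6 to 4 to 1 and 2.** The diynol is the double addition product of an ethynyl Grignard reagent (2) to an acetate ester (1). Its carbonate is the leaving group needed for the copper step.

**20 to 19 to 18.** The 1-arylcyclopropanol is the Kulinkovich product of the bis-silylated ester of commercial 18, so ring A is bought with all its atoms.

## Alternatives that were turned down

**Alternative 1:** Ring A is built last.
- **Disconnection:** the two ring A bonds flanking the acyl-bearing carbon are cut. This gives the ethynyl ketone A1 (the chromene with the bridge ending in C(=O)C≡CH, C8 oxygen as triisopropylsilyl ether, side-chain alcohol as triethylsilyl ether) and the bis-silyloxy diene A2.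
- **Forward key step:** a Diels–Alder addition (nucleophilic CH2 terminus of A2 to the alkyne β-carbon), expulsion of the methoxy group and loss of the trimethylsilyl groups should give A3, with both ring A phenols free and ortho/para to the ketone.
- **For it:** the polarity of both partners dictates the regiochemistry, and two C–C bonds form at once. Ring A never needs protection. On that point it is stronger than the chosen route, which carries two silyl ethers on ring A through a Kulinkovich reaction and a palladium coupling.
- **Against it:** ring A is a plain resorcinol that can be bought complete (18), so the main bond-forming event is spent on an achiral, trivial ring. The plan says nothing about C2, ring C or the side chain, which would still need an asymmetric method of their own. A1 is a nucleophile-sensitive ynone that must be assembled on the most advanced intermediate, and the bridge still has to be attached at C5. The side-chain alcohol needs its own protecting group.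
- **Comparison:** it is several steps longer in the linear sequence and removes none of the real difficulties. The chosen plan spends its key step on the stereocentre and attaches ring A in one coupling.

**Alternative 2:** The O1–C2 and C1'–C2' bonds are cut together.
- **Disconnection:** the precursors are the ortho-homoallyl phenol A4 and the acrylate A5.
- **Forward key step:** under divalent palladium (Pd(OCOCF3)2), a chiral bis(oxazoline) ligand of the BOXAX type and a quinone reoxidant, enantioselective 6-exo-trig oxypalladation of the 1,1-disubstituted alkene sets C2. The resulting alkylpalladium has no β-hydrogen and is trapped by A5 in a Heck reaction, giving the chroman enoate A6.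
- **For it:** this domino process is well established for 2-methylchromans with high enantioselectivity and a predictable sense of induction. It delivers ring C, C2 and three side-chain carbons in one step, already at the enoate stage that the chosen route reaches only as 15. On precedent and side-chain economy it is stronger than the chosen key step.
- **Against it:** A6 is a chroman. The C3=C4 alkene of 22 would have to be introduced afterwards by dehydrogenation of a bromine-deactivated ring B, beside an enoate or allylic alcohol with its own allylic positions. This late change of oxidation level is the weak point. A4 also needs a carbon substituent between the phenol and the bromine before ring closure, which costs extra steps.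
- **Comparison:** the chosen strategy gives ring C at the correct oxidation level from the outset, and its second alkyne reaches the aldehyde level in one step. It pays with an enantioselection that is not yet proven.

**Alternative 3:** The C3=C4 double bond is cut.
- **Disconnection:** the precursor is the triene A7, the ether of a tertiary divinyl carbinol with a phenol that carries a vinyl group at the future C4a.
- **Forward key step:** a chiral molybdenum alkylidene of the type Mo(N-2,6-iPr2C6H3)(CHCMe2Ph)(biphenolate) would initiate at the styrene, select one enantiotopic vinyl group in the ring-closing step and give the 2-vinylchromene A8.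
- **For it:** desymmetrising ring-closing metathesis of tertiary divinyl carbinol ethers to six-membered cyclic ethers is an established reaction class. The C3=C4 alkene arises at the right oxidation level, as in the chosen route. The selecting metallacyclobutane holds the metal and its ligands within bonding distance of C2, a tighter arrangement than a linear gold complex. On the likelihood of high enantioselectivity this alternative is stronger.
- **Against it:** A7 needs the ring B carbon between O1 and bromine vinylated before cyclisation, so a tetrasubstituted arene must be built first. The tertiary bis-allylic aryl ether has no counterpart to the copper-acetylide etherification and is hard to make from a hindered phenol. The molybdenum catalysts do not tolerate air or protic impurities. The vinyl group of A8 needs two steps to reach the aldehyde, where the ethynyl group of 12 needs one.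
- **Comparison:** the chosen strategy gives up the better-precedented selection step for a shorter and more reliable approach to the cyclisation substrate. The arene C–H is used as such, the ether is made by copper catalysis, and ring C and the side chain both come from one cheap symmetrical diyne.

Key step: step 6

Assumption: the sense of induction of the digold catalyst cannot be derived from a model with confidence. A first cyclisation settles the choice of ligand enantiomer.

## Route

Step 1
Reactants: 1 ethyl acetate; 2 ethynylmagnesium bromide
Product: 4 3-methylpenta-1,4-diyn-3-ol, via but-3-yn-2-one 3 (not isolated)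
Conditions: HC≡CMgBr (2.5 equiv), THF, 0 °C → rt; aq. NH4Cl
Reagents that add atoms: none
Why: Double Grignard addition to an ester; the ynone 3 formed after the first addition is more electrophilic than the ester and is consumed at once, and low temperature favours 1,2-addition.

Step 2
Reactants: 4 3-methylpenta-1,4-diyn-3-ol
Product: 6 methyl 3-methylpenta-1,4-diyn-3-yl carbonate, via lithium alkoxide 5 (not isolated)
Conditions: n-BuLi (1.0 equiv), THF, −78 °C; ClCO2Me, −78 → 0 °C
Reagents that add atoms: methyl chloroformate, COC(=O)Cl; n-butyllithium, [Li]CCCC (its lithium is kept in 5 only)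
Why: O-acylation of a tertiary alkoxide; one equivalent of base removes the hydroxyl proton, which is far more acidic than the alkyne C–H, and the carbonate is the leaving group needed for the copper-catalysed etherification.

Step 3
Reactants: 7 4-bromo-2-hydroxybenzaldehyde; 6 methyl 3-methylpenta-1,4-diyn-3-yl carbonate
Product: 8 4-bromo-2-[(3-methylpenta-1,4-diyn-3-yl)oxy]benzaldehyde
Conditions: CuCl2·2H2O (1 mol%), DBU (1.3 equiv), MeCN, −5 → 0 °C, argon
Reagents that add atoms: none
Why: Copper-catalysed propargylic etherification: the copper acetylide of 6 loses methyl carbonate to a copper allenylidene-type cation, which the phenoxide of 7 attacks at the tertiary carbon; the second ethynyl group stabilises this cation and the aldehyde is inert. Exclusion of air suppresses oxidative alkyne coupling.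

Step 4
Reactants: 8 4-bromo-2-[(3-methylpenta-1,4-diyn-3-yl)oxy]benzaldehyde
Product: 10 4-bromo-2-[(3-methylpenta-1,4-diyn-3-yl)oxy]phenol, via aryl formate 9 (not isolated)
Conditions: mCPBA (1.4 equiv), CH2Cl2, 0 °C → rt; then K2CO3 (0.2 equiv), MeOH, 0 °C
Reagents that add atoms: 3-chloroperbenzoic acid, OOC(=O)c1cccc(Cl)c1
Why: Baeyer–Villiger oxidation (Dakin-type): the aryl group, made electron-rich by the ortho alkoxy group, migrates in preference to hydride, and the formate 9 is cleaved by brief methanolysis; terminal alkynes are inert to the peracid. The formyl position becomes the C8 oxygen with regiochemistry fixed by 7.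

Step 5
Reactants: 10 4-bromo-2-[(3-methylpenta-1,4-diyn-3-yl)oxy]phenol
Product: 11 4-bromo-2-[(3-methylpenta-1,4-diyn-3-yl)oxy]-1-(triisopropylsilyloxy)benzene
Conditions: TIPSCl (1.2 equiv), imidazole (2.5 equiv), DMF, rt
Reagents that add atoms: chlorotriisopropylsilane, CC(C)[Si](Cl)(C(C)C)C(C)C
Why: Standard phenol silylation; the oxygen is capped before gold catalysis because a free ortho phenol would add to the activated alkyne, and the bulky silyl ether survives the borane, Grignard and palladium steps.

Step 6
Reactants: 11 4-bromo-2-[(3-methylpenta-1,4-diyn-3-yl)oxy]-1-(triisopropylsilyloxy)benzene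
Product: 12 (2S)-5-bromo-2-ethynyl-2-methyl-8-(triisopropylsilyloxy)-2H-chromene
Conditions: DTBM-SEGPHOS(AuCl)2 (3 mol%, one enantiomer, of the sense that gives the 2S configuration of 12), AgSbF6 (6 mol%), CH2Cl2, 4 Å molecular sieves, −20 °C → rt, dark
Reagents that add atoms: none
Why: Proposed new method: cationic monovalent gold, released from DTBM-SEGPHOS(AuCl)2 by AgSbF6, binds one ethynyl group of 11 as a π-complex; the arene carbon ortho to O1 (the future C4a, the only free ortho position because C8 carries the silyloxy group) attacks the terminal alkyne carbon anti to gold in a Friedel–Crafts-type step, the Wheland intermediate loses a proton, and protodeauration of the C3–Au bond leaves the C3=C4 alkene. The closest known reactions are the gold-catalysed hydroarylation of aryl propargyl ethers to 2H-chromenes, which sets no stereocentre of this kind, and chiral-gold cyclisations that desymmetrise 1,4-diynes with heteroatom nucleophiles; their combination on a diethynyl carbinol aryl ether is not established. Ring C closes in the 6-endo-dig mode, the normal mode for aryl propargyl ethers, since the 5-exo path would put the arene on the internal, more hindered alkyne carbon. C2 becomes stereogenic because only one of the two enantiotopic ethynyl groups is consumed; π-complexation is reversible, so the choice is made in the C4–C4a bond-forming transition state, where the half-chair of the nascent pyran ring places either the methyl or the spectator ethynyl group against the aryl walls of the ligand, and the second gold atom of the digold complex can hold the spectator alkyne. The step needs enantiotopic-group selectivity (from the catalyst), regioselectivity on ring B (secured by the C8 substituent), and chemoselectivity against O-cyclisation (secured by silylation in step 5) and against a second cyclisation (no further ortho C–H). The (2S) descriptor of 12 is the spatial arrangement of the target; the letter differs only because ethynyl outranks C3.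

Step 7
Reactants: 12 (2S)-5-bromo-2-ethynyl-2-methyl-8-(triisopropylsilyloxy)-2H-chromene
Product: 14 2-[(2R)-5-bromo-2-methyl-8-(triisopropylsilyloxy)-2H-chromen-2-yl]acetaldehyde, via alkenylborane 13 (not isolated)
Conditions: Cy2BH (from BH3·SMe2 and cyclohexene, 1.3 equiv), THF, 0 °C → rt; 30% H2O2, pH 7 phosphate buffer, 0 °C
Reagents that add atoms: hydrogen peroxide, OO; dicyclohexylborane, B(C1CCCCC1)C1CCCCC1 (its boron and cyclohexyl groups are kept in 13 only)
Why: Anti-Markovnikov syn hydroboration of the terminal alkyne by a hindered dialkylborane stops at mono-addition and is much faster than attack on the cis-disubstituted C3=C4 alkene next to the quaternary carbon; oxidation of 13 gives the enol and then the aldehyde. The buffered oxidant avoids base-induced β-elimination of the aryloxide; C2 is untouched, and its descriptor becomes R because CH2 ranks below C3.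

Step 8
Reactants: 14 2-[(2R)-5-bromo-2-methyl-8-(triisopropylsilyloxy)-2H-chromen-2-yl]acetaldehyde
Product: 15 ethyl (2E)-4-[(2R)-5-bromo-2-methyl-8-(triisopropylsilyloxy)-2H-chromen-2-yl]but-2-enoate
Conditions: Ph3P=CHCO2Et (1.3 equiv), CH2Cl2, rt
Reagents that add atoms: ethyl (triphenylphosphoranylidene)acetate, CCOC(=O)C=P(c1ccccc1)(c1ccccc1)c1ccccc1
Why: Wittig olefination with a stabilised ylide is E-selective and essentially neutral, so the β-aryloxy aldehyde is not enolised and C2 is not at risk.

Step 9
Reactants: 15 ethyl (2E)-4-[(2R)-5-bromo-2-methyl-8-(triisopropylsilyloxy)-2H-chromen-2-yl]but-2-enoate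
Product: 17 (3E)-5-[(2R)-5-bromo-2-methyl-8-(triisopropylsilyloxy)-2H-chromen-2-yl]-2-methylpent-3-en-2-ol, via methyl enone 16 (not isolated)
Conditions: MeMgBr (3.5 equiv), THF, −78 → 0 °C; aq. NH4Cl
Reagents that add atoms: methylmagnesium bromide, C[Mg]Br
Why: Double 1,2-addition of a Grignard reagent to the ester through enone 16; the aryl bromide and aryl silyl ether are inert to MeMgBr at this temperature, and the mild ammonium chloride quench spares the tertiary allylic alcohol.

Step 10
Reactants: 18 methyl 2,4-dihydroxybenzoate
Product: 19 methyl 2,4-bis(triisopropylsilyloxy)benzoate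
Conditions: TIPSOTf (2.4 equiv), 2,6-lutidine (3 equiv), CH2Cl2, 0 °C → rt
Reagents that add atoms: triisopropylsilyl trifluoromethanesulfonate, CC(C)[Si](OS(=O)(=O)C(F)(F)F)(C(C)C)C(C)C
Why: Silylation of both phenols; the triflate is needed for the hydrogen-bonded ortho phenol, and triisopropylsilyl is chosen because it resists migration to a neighbouring alkoxide and leaves together with the C8 group at the end.

Step 11
Reactants: 19 methyl 2,4-bis(triisopropylsilyloxy)benzoate
Product: 20 1-[2,4-bis(triisopropylsilyloxy)phenyl]cyclopropan-1-ol
Conditions: EtMgBr (3 equiv, slow addition), Ti(OiPr)4 (0.5 equiv), THF, 0 °C → rt; aq. NH4Cl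
Reagents that add atoms: ethylmagnesium bromide, CC[Mg]Br
Why: Kulinkovich cyclopropanation: the titanacyclopropane formed from EtMgBr and Ti(OiPr)4 acts as a 1,2-dicarbanion equivalent and converts the ester into the 1-arylcyclopropanol.

Step 12
Reactants: 17 (3E)-5-[(2R)-5-bromo-2-methyl-8-(triisopropylsilyloxy)-2H-chromen-2-yl]-2-methylpent-3-en-2-ol; 20 1-[2,4-bis(triisopropylsilyloxy)phenyl]cyclopropan-1-ol
Product: 21 1-[2,4-bis(triisopropylsilyloxy)phenyl]-3-[(2R)-2-[(2E)-4-hydroxy-4-methylpent-2-en-1-yl]-2-methyl-8-(triisopropylsilyloxy)-2H-chromen-5-yl]propan-1-one
Conditions: Pd(OAc)2 (5 mol%), XPhos (10 mol%), Cs2CO3 (2 equiv), toluene, 60 °C, dark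
Reagents that add atoms: none
Why: Palladium-catalysed ring-opening arylation of a cyclopropanol (homoenolate cross-coupling): oxidative addition of zerovalent palladium to the C5–Br bond, exchange with the cyclopropanolate, strain-driven β-carbon elimination and reductive elimination form the C5–CH2 bond; the bulky electron-rich phosphine favours reductive elimination over β-hydride elimination. The unstrained tertiary alcohol of 17 does not take part, and loss of a silyl group under the carbonate base would be harmless because all three are removed in step 13.

Step 13
Reactants: 21 1-[2,4-bis(triisopropylsilyloxy)phenyl]-3-[(2R)-2-[(2E)-4-hydroxy-4-methylpent-2-en-1-yl]-2-methyl-8-(triisopropylsilyloxy)-2H-chromen-5-yl]propan-1-one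
Product: 22 1-(2,4-dihydroxyphenyl)-3-[(2R)-8-hydroxy-2-[(2E)-4-hydroxy-4-methylpent-2-en-1-yl]-2-methyl-2H-chromen-5-yl]propan-1-one
Conditions: Bu4NF (4 equiv), AcOH (4 equiv), THF, 0 °C, dark
Reagents that add atoms: none
Why: Fluoride cleavage of the three aryl silyl ethers, buffered with acetic acid so that the phenols, the tertiary allylic alcohol and the chromene see neither strong base nor acid; no stereocentre is touched.

## Compound list

1 | ethyl acetate | CCOC(C)=O | starting material
2 | ethynylmagnesium bromide | C#C[Mg]Br | starting material
3 | but-3-yn-2-one | CC(=O)C#C | intermediate (not isolated)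
4 | 3-methylpenta-1,4-diyn-3-ol | CC(O)(C#C)C#C | intermediate
5 | lithium 3-methylpenta-1,4-diyn-3-olate | CC([O-])(C#C)C#C.[Li+] | intermediate (not isolated)
6 | methyl 3-methylpenta-1,4-diyn-3-yl carbonate | COC(=O)OC(C)(C#C)C#C | intermediate
7 | 4-bromo-2-hydroxybenzaldehyde | O=Cc1ccc(Br)cc1O | starting material
8 | 4-bromo-2-[(3-methylpenta-1,4-diyn-3-yl)oxy]benzaldehyde | O=Cc1ccc(Br)cc1OC(C)(C#C)C#C | intermediate
9 | 4-bromo-2-[(3-methylpenta-1,4-diyn-3-yl)oxy]phenyl formate | O=COc1ccc(Br)cc1OC(C)(C#C)C#C | intermediate (not isolated)
10 | 4-bromo-2-[(3-methylpenta-1,4-diyn-3-yl)oxy]phenol | Oc1ccc(Br)cc1OC(C)(C#C)C#C | intermediate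
11 | 4-bromo-2-[(3-methylpenta-1,4-diyn-3-yl)oxy]-1-(triisopropylsilyloxy)benzene | C#CC(C)(C#C)Oc1cc(Br)ccc1O[Si](C(C)C)(C(C)C)C(C)C | intermediate
12 | (2S)-5-bromo-2-ethynyl-2-methyl-8-(triisopropylsilyloxy)-2H-chromene | C#C[C@]1(C)C=Cc2c(Br)ccc(O[Si](C(C)C)(C(C)C)C(C)C)c2O1 | intermediate
13 | dicyclohexyl{(E)-2-[(2R)-5-bromo-2-methyl-8-(triisopropylsilyloxy)-2H-chromen-2-yl]ethenyl}borane | C1CCCCC1B(/C=C/[C@]1(C)C=Cc2c(Br)ccc(O[Si](C(C)C)(C(C)C)C(C)C)c2O1)C1CCCCC1 | intermediate (not isolated)
14 | 2-[(2R)-5-bromo-2-methyl-8-(triisopropylsilyloxy)-2H-chromen-2-yl]acetaldehyde | O=CC[C@]1(C)C=Cc2c(Br)ccc(O[Si](C(C)C)(C(C)C)C(C)C)c2O1 | intermediate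
15 | ethyl (2E)-4-[(2R)-5-bromo-2-methyl-8-(triisopropylsilyloxy)-2H-chromen-2-yl]but-2-enoate | CCOC(=O)/C=C/C[C@]1(C)C=Cc2c(Br)ccc(O[Si](C(C)C)(C(C)C)C(C)C)c2O1 | intermediate
16 | (3E)-5-[(2R)-5-bromo-2-methyl-8-(triisopropylsilyloxy)-2H-chromen-2-yl]pent-3-en-2-one | CC(=O)/C=C/C[C@]1(C)C=Cc2c(Br)ccc(O[Si](C(C)C)(C(C)C)C(C)C)c2O1 | intermediate (not isolated)
17 | (3E)-5-[(2R)-5-bromo-2-methyl-8-(triisopropylsilyloxy)-2H-chromen-2-yl]-2-methylpent-3-en-2-ol | CC(C)(O)/C=C/C[C@]1(C)C=Cc2c(Br)ccc(O[Si](C(C)C)(C(C)C)C(C)C)c2O1 | intermediate
18 | methyl 2,4-dihydroxybenzoate | COC(=O)c1ccc(O)cc1O | starting material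
19 | methyl 2,4-bis(triisopropylsilyloxy)benzoate | COC(=O)c1ccc(O[Si](C(C)C)(C(C)C)C(C)C)cc1O[Si](C(C)C)(C(C)C)C(C)C | intermediate
20 | 1-[2,4-bis(triisopropylsilyloxy)phenyl]cyclopropan-1-ol | OC1(CC1)c1ccc(O[Si](C(C)C)(C(C)C)C(C)C)cc1O[Si](C(C)C)(C(C)C)C(C)C | intermediate
21 | 1-[2,4-bis(triisopropylsilyloxy)phenyl]-3-[(2R)-2-[(2E)-4-hydroxy-4-methylpent-2-en-1-yl]-2-methyl-8-(triisopropylsilyloxy)-2H-chromen-5-yl]propan-1-one | CC(C)(O)/C=C/C[C@]1(C)C=Cc2c(CCC(=O)c3ccc(O[Si](C(C)C)(C(C)C)C(C)C)cc3O[Si](C(C)C)(C(C)C)C(C)C)ccc(O[Si](C(C)C)(C(C)C)C(C)C)c2O1 | intermediate
22 | 1-(2,4-dihydroxyphenyl)-3-[(2R)-8-hydroxy-2-[(2E)-4-hydroxy-4-methylpent-2-en-1-yl]-2-methyl-2H-chromen-5-yl]propan-1-one | CC(C)(O)/C=C/C[C@]1(C)C=Cc2c(CCC(=O)c3ccc(O)cc3O)ccc(O)c2O1 | target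

## Step count and risks

Total: 13 steps. Longest linear sequence: 11 steps (steps 1–9, 12, 13, from ethyl acetate); steps 10 and 11 form the side branch to 20.

**Step 6 (key step).**
- **Risk:** weak discrimination between the enantiotopic alkynes is the most likely failure. The two-coordinate gold centre holds the ligand far from C2, and methyl and ethynyl differ little in size. Ring closure at the bromine-flanked, only moderately activated carbon may also be slow. A higher temperature would then open racemising channels (a gold-promoted propargyl Claisen/allenyl pathway, or reversible ionisation of the C2–O1 bond).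
- **Fallback:** known chemistry, setting out from 11. Cyclisation with the achiral catalyst Ph3PAuNTf2 in CH2Cl2 would give racemic 5-bromo-2-ethynyl-2-methyl-8-(triisopropylsilyloxy)-2H-chromene F1. If gold fails altogether, the thermal rearrangement of the aryl propargyl ether in N,N-diethylaniline at 180 °C (propargyl Claisen, 1,5-hydrogen shift, oxa-6π closure) would give the same racemate. Preparative chromatography of F1 on a chiral stationary phase would separate 12 from its enantiomer (2R)-5-bromo-2-ethynyl-2-methyl-8-(triisopropylsilyloxy)-2H-chromene F2, and the route is rejoined at 12.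

**Step 3.**
- **Risk:** side reactions of the copper acetylide of a doubly terminal diyne (oxidative alkyne coupling, oligomerisation), elimination of the carbonate towards an enediyne, or sluggish attack by the hydrogen-bonded ortho-formyl phenoxide.
- **Fallback:** the aryl–oxygen bond is formed instead of the alkyl–oxygen bond, setting out from 4. Deprotonation with KN(SiMe3)2 in THF at −78 °C would give potassium 3-methylpenta-1,4-diyn-3-olate F3. Nucleophilic aromatic substitution on commercial 4-bromo-2-fluorobenzaldehyde F4 (THF/DMF, 0 °C → rt) would displace the fluoride ortho to the formyl group and return to the route at 8. No copper is involved and step 2 is not needed.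

**Step 7.**
- **Risk:** β-elimination of the aryloxide from the aldehyde (O1 is β to the carbonyl) during the oxidative work-up, which would open ring C and erase C2; competing hydroboration of C3=C4 is a lesser risk.
- **Fallback:** setting out from 12, semihydrogenation (H2, Pd/CaCO3 poisoned with Pb(OAc)2, quinoline, EtOAc) would give (2R)-5-bromo-2-ethenyl-2-methyl-8-(triisopropylsilyloxy)-2H-chromene F5, the same structure as A8. 9-BBN in THF followed by NaBO3·4H2O would hydroborate only the monosubstituted alkene and give 2-[(2R)-5-bromo-2-methyl-8-(triisopropylsilyloxy)-2H-chromen-2-yl]ethan-1-ol F6, a β-aryloxy alcohol that cannot eliminate. Oxidation of F6 with Dess–Martin periodinane (NaHCO3, CH2Cl2) in the presence of Ph3P=CHCO2Et would generate the aldehyde under neutral conditions and trap it at once, returning to the route at 15.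

**Step 12.**
- **Risk:** β-hydride elimination of the palladium homoenolate (enone formation and reduction of the arene) and slow oxidative addition at the electron-rich, ortho-substituted C5–Br bond. If the temperature has to be raised, thermal electrocyclic opening of the chromene threatens C2. The supply of 20 may also suffer from silyl transfer from the ortho oxygen to the cyclopropanolate in step 11.
- **Fallback:** setting out from 19 and 17, without 20. Reduction of 19 with iBu2AlH (toluene, −78 °C) would give 2,4-bis(triisopropylsilyloxy)benzaldehyde F7, and vinylmagnesium bromide (THF, −78 °C) would give racemic 1-[2,4-bis(triisopropylsilyloxy)phenyl]prop-2-en-1-ol F8. A Heck reaction of 17 with F8 (Pd(OAc)2, Bu4NCl, NaHCO3, DMF, 60 °C) would arylate the terminal alkene carbon; β-hydride elimination towards the carbinol carbon and tautomerisation would give the saturated ketone and return to the route at 21.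

## Further compounds

F1 | step 6 | racemic 5-bromo-2-ethynyl-2-methyl-8-(triisopropylsilyloxy)-2H-chromene | C#CC1(C)C=Cc2c(Br)ccc(O[Si](C(C)C)(C(C)C)C(C)C)c2O1
F2 | step 6 | (2R)-5-bromo-2-ethynyl-2-methyl-8-(triisopropylsilyloxy)-2H-chromene | C#C[C@@]1(C)C=Cc2c(Br)ccc(O[Si](C(C)C)(C(C)C)C(C)C)c2O1
F3 | step 3 | potassium 3-methylpenta-1,4-diyn-3-olate | CC([O-])(C#C)C#C.[K+]
F4 | step 3 | 4-bromo-2-fluorobenzaldehyde | O=Cc1ccc(Br)cc1F
F5 | step 7 | (2R)-5-bromo-2-ethenyl-2-methyl-8-(triisopropylsilyloxy)-2H-chromene | C=C[C@]1(C)C=Cc2c(Br)ccc(O[Si](C(C)C)(C(C)C)C(C)C)c2O1
F6 | step 7 | 2-[(2R)-5-bromo-2-methyl-8-(triisopropylsilyloxy)-2H-chromen-2-yl]ethan-1-ol | OCC[C@]1(C)C=Cc2c(Br)ccc(O[Si](C(C)C)(C(C)C)C(C)C)c2O1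
F7 | step 12 | 2,4-bis(triisopropylsilyloxy)benzaldehyde | O=Cc1ccc(O[Si](C(C)C)(C(C)C)C(C)C)cc1O[Si](C(C)C)(C(C)C)C(C)C
F8 | step 12 | racemic 1-[2,4-bis(triisopropylsilyloxy)phenyl]prop-2-en-1-ol | C=CC(O)c1ccc(O[Si](C(C)C)(C(C)C)C(C)C)cc1O[Si](C(C)C)(C(C)C)C(C)C
A1 | alternative 1 | 5-[(2R)-2-methyl-2-[(2E)-4-methyl-4-(triethylsilyloxy)pent-2-en-1-yl]-8-(triisopropylsilyloxy)-2H-chromen-5-yl]pent-1-yn-3-one | CC(C)(O[Si](CC)(CC)CC)/C=C/C[C@]1(C)C=Cc2c(CCC(=O)C#C)ccc(O[Si](C(C)C)(C(C)C)C(C)C)c2O1
A2 | alternative 1 | 1-methoxy-1,3-bis(trimethylsilyloxy)buta-1,3-diene | COC(O[Si](C)(C)C)=CC(=C)O[Si](C)(C)C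
A3 | alternative 1 | 1-(2,4-dihydroxyphenyl)-3-[(2R)-2-methyl-2-[(2E)-4-methyl-4-(triethylsilyloxy)pent-2-en-1-yl]-8-(triisopropylsilyloxy)-2H-chromen-5-yl]propan-1-one | CC(C)(O[Si](CC)(CC)CC)/C=C/C[C@]1(C)C=Cc2c(CCC(=O)c3ccc(O)cc3O)ccc(O[Si](C(C)C)(C(C)C)C(C)C)c2O1
A4 | alternative 2 | 3-bromo-2-(3-methylbut-3-en-1-yl)-6-(triisopropylsilyloxy)phenol | C=C(C)CCc1c(Br)ccc(O[Si](C(C)C)(C(C)C)C(C)C)c1O
A5 | alternative 2 | methyl acrylate | C=CC(=O)OC
A6 | alternative 2 | methyl (2E)-4-[(2S)-5-bromo-2-methyl-8-(triisopropylsilyloxy)-3,4-dihydro-2H-chromen-2-yl]but-2-enoate | COC(=O)/C=C/C[C@]1(C)CCc2c(Br)ccc(O[Si](C(C)C)(C(C)C)C(C)C)c2O1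
A7 | alternative 3 | 1-bromo-2-ethenyl-3-[(3-methylpenta-1,4-dien-3-yl)oxy]-4-(triisopropylsilyloxy)benzene | C=CC(C)(C=C)Oc1c(C=C)c(Br)ccc1O[Si](C(C)C)(C(C)C)C(C)C
A8 | alternative 3 | (2R)-5-bromo-2-ethenyl-2-methyl-8-(triisopropylsilyloxy)-2H-chromene | C=C[C@]1(C)C=Cc2c(Br)ccc(O[Si](C(C)C)(C(C)C)C(C)C)c2O1
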